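**Strategy.** The target is a tetramer. Benzylated units are joined by three Lewis acid-mediated C4→C8 couplings, and the terminal epicatechin is built de novo. Its ring C is cut at O1–C2 and C3–C4: O1 and C4 sit ortho on ring A, as in a salicylaldehyde, and C2–C3 is the Cβ–Cα pair of a cinnamaldehyde carrying ring B. An aminocatalytic oxa-Michael/aldol condensation forms both bonds in one operation and sets C2; the formyl group left on C3 is then exchanged for oxygen by Baeyer–Villiger oxidation, and cis-selective reduction gives the 3-ol.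

Key step: step 3

Remark on the chemistry: the SMILES is read as four 2R,3R flavan-3-ol units (three epigallocatechin, the third as its 3-O-gallate, and a terminal epicatechin) joined by three 4β→8 (3,4-trans) bonds. The sense of induction in step 3 is assigned from the usual shielding model of the iminium ion; should it prove opposite, the enantiomeric catalyst is used. Compounds 1, 3, 4, 10 and 13 are purchased.

**Step 1**
Reactants: 1 2,4,6-trihydroxybenzaldehyde
Product: 2 2-hydroxy-4,6-bis(benzyloxy)benzaldehyde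
Conditions: BnBr (2.1 equiv), K2CO3, DMF, 0 °C to rt
Reagents that add atoms: benzyl bromide BrCc1ccccc1
Why: Williamson etherification should stop at the dibenzyl ether because the remaining ortho hydroxyl is held in a hydrogen bond to the formyl group and is the least nucleophilic of the three.

**Step 2**
Reactants: 3 3,4-bis(benzyloxy)benzaldehyde; 4 (triphenylphosphoranylidene)acetaldehyde
Product: 5 (E)-3-[3,4-bis(benzyloxy)phenyl]prop-2-enal
Conditions: toluene, 80 °C
Reagents that add atoms: none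
Why: Wittig olefination with a stabilised formyl ylide should give the E-configured enal by two-carbon homologation.

**Step 3**
Reactants: 2 2-hydroxy-4,6-bis(benzyloxy)benzaldehyde; 5 (E)-3-[3,4-bis(benzyloxy)phenyl]prop-2-enal
Product: 6 (2R)-5,7-bis(benzyloxy)-2-[3,4-bis(benzyloxy)phenyl]-2H-chromene-3-carbaldehyde
Conditions: (S)-2-[diphenyl(trimethylsilyloxy)methyl]pyrrolidine (20 mol %), 2-nitrobenzoic acid (20 mol %), 4 Å MS, toluene, rt
Reagents that add atoms: none
Why: The amine catalyst condenses with enal 5 to an E-configured iminium ion, the phenolic oxygen of 2 adds to C-β (oxa-Michael, O1–C2), and the resulting enamine attacks the ortho formyl carbon (intramolecular aldol, C3–C4); loss of water then releases the catalyst and the conjugated 2H-chromene. The closest known reaction type is the aminocatalytic domino oxa-Michael/aldol condensation of salicylaldehydes with cinnamaldehydes. Ring C closes in the aldol event as a 6-exo-trig attack of the enamine carbon on the aldehyde carbonyl, the preceding oxa-Michael addition being intermolecular. The only stereocenter formed, C2, is controlled by the catalyst: the diphenyl(silyloxy)methyl group shields the Re face of C-β, so oxygen should add to the Si face and give the 2R configuration. The step needs chemoselectivity between the two aldehydes and a product that does not racemise: only enal 5 can form a conjugated iminium acceptor, aldehyde 2 can act only as O-nucleophile and aldol acceptor because its OH and CHO are ortho, and C2–H of 6 is cross-conjugated to the formyl group and therefore not acidified.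

**Step 4**
Reactants: 6 (2R)-5,7-bis(benzyloxy)-2-[3,4-bis(benzyloxy)phenyl]-2H-chromene-3-carbaldehyde
Product: 8 (2R)-5,7-bis(benzyloxy)-2-[3,4-bis(benzyloxy)phenyl]chroman-3-one, via enol formate 7 (not isolated)
Conditions: mCPBA (1.05 equiv), CH2Cl2, −20 to 0 °C; aq. NaHCO3 wash; then KHCO3 (cat.), MeOH, 0 °C
Reagents that add atoms: 3-chloroperoxybenzoic acid O=C(OO)c1cccc(Cl)c1
Why: Baeyer–Villiger oxidation of the conjugated aldehyde, in which the electron-rich alkenyl carbon C3 migrates to oxygen in preference to hydrogen, should give the enol formate, and mild methanolysis frees the enol, which ketonises by protonation at C4 so that C4 becomes the methylene group while C2 is not touched.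

**Step 5**
Reactants: 8 (2R)-5,7-bis(benzyloxy)-2-[3,4-bis(benzyloxy)phenyl]chroman-3-one
Product: 9 (2R,3R)-5,7-bis(benzyloxy)-2-[3,4-bis(benzyloxy)phenyl]chroman-3-ol (5,7,3',4'-tetra-O-benzyl-(−)-epicatechin)
Conditions: LiBH(s-Bu)3 (L-Selectride), THF, −78 °C; then H2O
Reagents that add atoms: none
Why: In this substrate-controlled ketone reduction the bulky hydride should attack C3 from the face opposite the C2 aryl group, placing the hydroxyl cis to ring B (3R), as is established for benzylated flavan-3-ones.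

**Step 6**
Reactants: 10 (−)-epigallocatechin
Product: 11 (2R,3R)-5,7-bis(benzyloxy)-2-[3,4,5-tris(benzyloxy)phenyl]chroman-3-ol
Conditions: BnBr (5.5 equiv), K2CO3, DMF, 0 °C to rt, argon
Reagents that add atoms: benzyl bromide BrCc1ccccc1
Why: Williamson etherification under K2CO3 should alkylate only the five phenolic hydroxyls, since the secondary C3 alcohol is not deprotonated by carbonate, and C2 and C3 are untouched.

**Step 7**
Reactants: 11 (2R,3R)-5,7-bis(benzyloxy)-2-[3,4,5-tris(benzyloxy)phenyl]chroman-3-ol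
Product: 12 (2R,3R,4S)-5,7-bis(benzyloxy)-4-(2-ethoxyethoxy)-2-[3,4,5-tris(benzyloxy)phenyl]chroman-3-ol (4β ether, 3,4-trans)
Conditions: DDQ (2 equiv), 2-ethoxyethanol, CH2Cl2, rt
Reagents that add atoms: 2-ethoxyethanol CCOCCO
Why: DDQ abstracts hydride from the benzylic C4 position activated by the 5,7-dioxygenated ring A, and the resulting cation is trapped by 2-ethoxyethanol on the face anti to the C3 hydroxyl and the C2 aryl group, which should give the 4β ether as in the known C4 oxidation of benzylated flavan-3-ols.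

**Step 8**
Reactants: 12 (2R,3R,4S)-5,7-bis(benzyloxy)-4-(2-ethoxyethoxy)-2-[3,4,5-tris(benzyloxy)phenyl]chroman-3-ol; 13 3,4,5-tris(benzyloxy)benzoic acid
Product: 14 (2R,3R,4S)-5,7-bis(benzyloxy)-4-(2-ethoxyethoxy)-2-[3,4,5-tris(benzyloxy)phenyl]chroman-3-yl 3,4,5-tris(benzyloxy)benzoate
Conditions: DCC, DMAP (cat.), CH2Cl2, rt
Reagents that add atoms: none
Why: Steglich esterification should acylate the secondary C3 hydroxyl with retention of configuration and leave the C4 acetal-type ether intact under these neutral conditions.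

**Step 9**
Reactants: 14 galloylated C4 electrophile; 9 5,7,3',4'-tetra-O-benzyl-(−)-epicatechin
Product: 15 dodeca-O-benzyl dimer, 3-O-[3,4,5-tris(benzyloxy)benzoyl]-5,7,3',4',5'-penta-O-benzylepigallocatechin-(4β→8)-5,7,3',4'-tetra-O-benzylepicatechin
Conditions: Me3SiOTf (0.3 equiv), CH2Cl2, −78 to −40 °C; 9 in excess (3 equiv, recovered)
Reagents that add atoms: none
Why: Me3SiOTf ionises the C4 ether of 14 to a benzylic cation stabilised by ring A, and Friedel–Crafts attack by C8 of 9, its most nucleophilic and least hindered position, on the face anti to the 3-acyloxy and 2-aryl groups should give the 4β→8 (3,4-trans) bond, the excess of 9 suppressing self-condensation of 14.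

**Step 10**
Reactants: 12 C4 electrophile of penta-O-benzylepigallocatechin; 15 dodeca-O-benzyl dimer
Product: 16 heptadeca-O-benzyl trimer, 5,7,3',4',5'-penta-O-benzylepigallocatechin-(4β→8)-[3-O-tris(benzyloxy)benzoyl-penta-O-benzylepigallocatechin]-(4β→8)-tetra-O-benzylepicatechin
Conditions: Me3SiOTf (0.3 equiv), CH2Cl2, −78 °C; 12 added slowly to 15 (2.5 equiv, excess recovered)
Reagents that add atoms: none
Why: In the same flavan-4-yl cation arylation the cation from 12 should be intercepted by the only unsubstituted C8 position of 15 (on the gallate-bearing unit; the C6 positions are flanked by two benzyloxy groups), anti to the C3 and C2 substituents to give the 4β→8 bond, with 15 in excess to outcompete self-condensation of 12.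

**Step 11**
Reactants: 12 C4 electrophile of penta-O-benzylepigallocatechin; 16 heptadeca-O-benzyl trimer
Product: 17 docosa-O-benzyl tetramer
Conditions: Me3SiOTf (0.3 equiv), CH2Cl2, −78 °C; 12 added slowly to 16 (2 equiv, excess recovered)
Reagents that add atoms: none
Why: The third cation arylation should again take place at the single free C8 position, now on the uppermost unit of 16, and anti to the C3 hydroxyl and C2 aryl group of the cation, which sets the last 4β→8 bond.

**Step 12**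
Reactants: 17 docosa-O-benzyl tetramer
Product: 18 CNP0305998.1
Conditions: H2 (1 atm), Pd(OH)2/C, THF/MeOH/H2O, rt, then filtration and lyophilisation under argon
Reagents that add atoms: none
Why: Hydrogenolysis over Pd(OH)2/C should cleave all twenty-two benzyl ethers under neutral conditions that leave the gallate ester, the acid-labile interflavan bonds and every stereocenter untouched.

**Compound list**

1 | 2,4,6-trihydroxybenzaldehyde | O=Cc1c(O)cc(O)cc1O | starting material
2 | 2-hydroxy-4,6-bis(benzyloxy)benzaldehyde | O=Cc1c(O)cc(OCc2ccccc2)cc1OCc1ccccc1 | intermediate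
3 | 3,4-bis(benzyloxy)benzaldehyde | O=Cc1ccc(OCc2ccccc2)c(OCc2ccccc2)c1 | starting material
4 | (triphenylphosphoranylidene)acetaldehyde | O=CC=P(c1ccccc1)(c1ccccc1)c1ccccc1 | starting material
5 | (E)-3-[3,4-bis(benzyloxy)phenyl]prop-2-enal | O=C/C=C/c1ccc(OCc2ccccc2)c(OCc2ccccc2)c1 | intermediate
6 | (2R)-5,7-bis(benzyloxy)-2-[3,4-bis(benzyloxy)phenyl]-2H-chromene-3-carbaldehyde | O=CC1=Cc2c(OCc3ccccc3)cc(OCc3ccccc3)cc2O[C@@H]1c1ccc(OCc2ccccc2)c(OCc2ccccc2)c1 | intermediate
7 | (2R)-5,7-bis(benzyloxy)-2-[3,4-bis(benzyloxy)phenyl]-2H-chromen-3-yl formate | O=COC1=Cc2c(OCc3ccccc3)cc(OCc3ccccc3)cc2O[C@@H]1c1ccc(OCc2ccccc2)c(OCc2ccccc2)c1 | intermediate (not isolated)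
8 | (2R)-5,7-bis(benzyloxy)-2-[3,4-bis(benzyloxy)phenyl]chroman-3-one | O=C1Cc2c(OCc3ccccc3)cc(OCc3ccccc3)cc2O[C@@H]1c1ccc(OCc2ccccc2)c(OCc2ccccc2)c1 | intermediate
9 | (2R,3R)-5,7-bis(benzyloxy)-2-[3,4-bis(benzyloxy)phenyl]chroman-3-ol | O[C@@H]1Cc2c(OCc3ccccc3)cc(OCc3ccccc3)cc2O[C@@H]1c1ccc(OCc2ccccc2)c(OCc2ccccc2)c1 | intermediate
10 | (−)-epigallocatechin, (2R,3R)-2-(3,4,5-trihydroxyphenyl)chromane-3,5,7-triol | O[C@@H]1Cc2c(O)cc(O)cc2O[C@@H]1c1cc(O)c(O)c(O)c1 | starting material
11 | (2R,3R)-5,7-bis(benzyloxy)-2-[3,4,5-tris(benzyloxy)phenyl]chroman-3-ol | O[C@@H]1Cc2c(OCc3ccccc3)cc(OCc3ccccc3)cc2O[C@@H]1c1cc(OCc2ccccc2)c(OCc2ccccc2)c(OCc2ccccc2)c1 | intermediate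
12 | (2R,3R,4S)-5,7-bis(benzyloxy)-4-(2-ethoxyethoxy)-2-[3,4,5-tris(benzyloxy)phenyl]chroman-3-ol | CCOCCO[C@H]1c2c(OCc3ccccc3)cc(OCc3ccccc3)cc2O[C@H](c2cc(OCc3ccccc3)c(OCc3ccccc3)c(OCc3ccccc3)c2)[C@@H]1O | intermediate
13 | 3,4,5-tris(benzyloxy)benzoic acid | OC(=O)c1cc(OCc2ccccc2)c(OCc2ccccc2)c(OCc2ccccc2)c1 | starting material
14 | (2R,3R,4S)-5,7-bis(benzyloxy)-4-(2-ethoxyethoxy)-2-[3,4,5-tris(benzyloxy)phenyl]chroman-3-yl 3,4,5-tris(benzyloxy)benzoate | CCOCCO[C@H]1c2c(OCc3ccccc3)cc(OCc3ccccc3)cc2O[C@H](c2cc(OCc3ccccc3)c(OCc3ccccc3)c(OCc3ccccc3)c2)[C@@H]1OC(=O)c1cc(OCc2ccccc2)c(OCc2ccccc2)c(OCc2ccccc2)c1 | intermediate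
15 | dodeca-O-benzyl dimer (benzylated epigallocatechin 3-O-gallate-(4β→8)-epicatechin, 3-OH of the lower unit free) | O=C(O[C@@H]1[C@@H](c2c(OCc7ccccc7)cc(OCc7ccccc7)c3c2O[C@H](c2ccc(OCc7ccccc7)c(OCc7ccccc7)c2)[C@H](O)C3)c2c(OCc7ccccc7)cc(OCc7ccccc7)cc2O[C@@H]1c1cc(OCc7ccccc7)c(OCc7ccccc7)c(OCc7ccccc7)c1)c1cc(OCc7ccccc7)c(OCc7ccccc7)c(OCc7ccccc7)c1 | intermediate
16 | heptadeca-O-benzyl trimer (benzylated epigallocatechin-(4β→8)-epigallocatechin 3-O-gallate-(4β→8)-epicatechin) | O=C(O[C@@H]1[C@@H](c2c(OCc7ccccc7)cc(OCc7ccccc7)c3c2O[C@H](c2ccc(OCc7ccccc7)c(OCc7ccccc7)c2)[C@H](O)C3)c2c(OCc7ccccc7)cc(OCc7ccccc7)c([C@H]3c4c(OCc7ccccc7)cc(OCc7ccccc7)cc4O[C@H](c4cc(OCc7ccccc7)c(OCc7ccccc7)c(OCc7ccccc7)c4)[C@@H]3O)c2O[C@@H]1c1cc(OCc7ccccc7)c(OCc7ccccc7)c(OCc7ccccc7)c1)c1cc(OCc7ccccc7)c(OCc7ccccc7)c(OCc7ccccc7)c1 | intermediate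
17 | docosa-O-benzyl tetramer (all phenols of the target as benzyl ethers) | O=C(O[C@@H]1[C@@H](c2c(OCc7ccccc7)cc(OCc7ccccc7)c3c2O[C@H](c2ccc(OCc7ccccc7)c(OCc7ccccc7)c2)[C@H](O)C3)c2c(OCc7ccccc7)cc(OCc7ccccc7)c([C@H]3c4c(OCc7ccccc7)cc(OCc7ccccc7)c([C@H]5c6c(OCc7ccccc7)cc(OCc7ccccc7)cc6O[C@H](c6cc(OCc7ccccc7)c(OCc7ccccc7)c(OCc7ccccc7)c6)[C@@H]5O)c4O[C@H](c4cc(OCc7ccccc7)c(OCc7ccccc7)c(OCc7ccccc7)c4)[C@@H]3O)c2O[C@@H]1c1cc(OCc7ccccc7)c(OCc7ccccc7)c(OCc7ccccc7)c1)c1cc(OCc7ccccc7)c(OCc7ccccc7)c(OCc7ccccc7)c1 | intermediate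
18 | CNP0305998.1 | O=C(O[C@@H]1[C@@H](c2c(O)cc(O)c3c2O[C@H](c2ccc(O)c(O)c2)[C@H](O)C3)c2c(O)cc(O)c([C@H]3c4c(O)cc(O)c([C@H]5c6c(O)cc(O)cc6O[C@H](c6cc(O)c(O)c(O)c6)[C@@H]5O)c4O[C@H](c4cc(O)c(O)c(O)c4)[C@@H]3O)c2O[C@@H]1c1cc(O)c(O)c(O)c1)c1cc(O)c(O)c(O)c1 | target

**Step count and risks**

Total step count: 12. Longest linear sequence: 8 steps (steps 1, 3, 4, 5, 9, 10, 11, 12).

Steps most likely to fail:

Step 3. The aldehyde of 2 is electron-rich and hydrogen-bonded, so the aldol closure may be too slow; the reversible oxa-Michael adduct could then revert, stalling conversion or eroding facial selectivity at C2. The fallback sets out from 2 and comes back at 8. It changes the acceptor to the purchased nitroalkene (E)-1,2-bis(benzyloxy)-4-(2-nitroethenyl)benzene F1. An enantioselective tandem oxa-Michael/Henry condensation under chiral secondary amine/salicylic acid co-catalysis (aromatic iminium activation of 2) would form the same two bonds and give (2R)-5,7-bis(benzyloxy)-2-[3,4-bis(benzyloxy)phenyl]-3-nitro-2H-chromene F2, which can be enriched by recrystallisation. Reductive hydrolysis of the nitroalkene (Fe powder, AcOH/H2O, 70 °C) would then give ketone 8 directly.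

Step 4. The peracid may epoxidise the electron-rich enol formate (over-oxidation), and C2 configuration may be lost by enolisation during formate cleavage. The fallback sets out from 6 and comes back at 8. Pinnick oxidation (NaClO2, NaH2PO4, 2-methyl-2-butene, t-BuOH/H2O) would give (2R)-5,7-bis(benzyloxy)-2-[3,4-bis(benzyloxy)phenyl]-2H-chromene-3-carboxylic acid F3. Curtius degradation with diphenylphosphoryl azide and Et3N in toluene would pass through the acyl azide F4 and, at 80 °C, the vinyl isocyanate (2R)-5,7-bis(benzyloxy)-2-[3,4-bis(benzyloxy)phenyl]-3-isocyanato-2H-chromene F5. Dilute aqueous HCl in THF would hydrolyse F5 through the enamine to 8.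

Step 10. Self-condensation of the C8-unprotected electrophile 12 may compete with chain extension and give oligomer mixtures. The fallback sets out from 11 and comes back at 16. Bromination with N-bromosuccinimide (CH2Cl2, −78 °C) would give (2R,3R)-5,7-bis(benzyloxy)-8-bromo-2-[3,4,5-tris(benzyloxy)phenyl]chroman-3-ol F6. DDQ/2-ethoxyethanol would convert it to the C8-capped electrophile (2R,3R,4S)-5,7-bis(benzyloxy)-8-bromo-4-(2-ethoxyethoxy)-2-[3,4,5-tris(benzyloxy)phenyl]chroman-3-ol F7, which cannot act as a nucleophile. Equimolar coupling of F7 with 15 (Me3SiOTf, CH2Cl2, −78 °C) would give the 8-bromo heptadeca-O-benzyl trimer F8, and radical debromination (Bu3SnH, AIBN, toluene, 80 °C) would return 16.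

**Further compounds**

F1 | step 3 | (E)-1,2-bis(benzyloxy)-4-(2-nitroethenyl)benzene (purchased) | O=[N+]([O-])/C=C/c1ccc(OCc2ccccc2)c(OCc2ccccc2)c1
F2 | step 3 | (2R)-5,7-bis(benzyloxy)-2-[3,4-bis(benzyloxy)phenyl]-3-nitro-2H-chromene | O=[N+]([O-])C1=Cc2c(OCc3ccccc3)cc(OCc3ccccc3)cc2O[C@@H]1c1ccc(OCc2ccccc2)c(OCc2ccccc2)c1
F3 | step 4 | (2R)-5,7-bis(benzyloxy)-2-[3,4-bis(benzyloxy)phenyl]-2H-chromene-3-carboxylic acid | OC(=O)C1=Cc2c(OCc3ccccc3)cc(OCc3ccccc3)cc2O[C@@H]1c1ccc(OCc2ccccc2)c(OCc2ccccc2)c1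
F4 | step 4 | (2R)-5,7-bis(benzyloxy)-2-[3,4-bis(benzyloxy)phenyl]-2H-chromene-3-carbonyl azide | [N-]=[N+]=NC(=O)C1=Cc2c(OCc3ccccc3)cc(OCc3ccccc3)cc2O[C@@H]1c1ccc(OCc2ccccc2)c(OCc2ccccc2)c1
F5 | step 4 | (2R)-5,7-bis(benzyloxy)-2-[3,4-bis(benzyloxy)phenyl]-3-isocyanato-2H-chromene | O=C=NC1=Cc2c(OCc3ccccc3)cc(OCc3ccccc3)cc2O[C@@H]1c1ccc(OCc2ccccc2)c(OCc2ccccc2)c1
F6 | step 10 | (2R,3R)-5,7-bis(benzyloxy)-8-bromo-2-[3,4,5-tris(benzyloxy)phenyl]chroman-3-ol | O[C@@H]1Cc2c(OCc3ccccc3)cc(OCc3ccccc3)c(Br)c2O[C@@H]1c1cc(OCc2ccccc2)c(OCc2ccccc2)c(OCc2ccccc2)c1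
F7 | step 10 | (2R,3R,4S)-5,7-bis(benzyloxy)-8-bromo-4-(2-ethoxyethoxy)-2-[3,4,5-tris(benzyloxy)phenyl]chroman-3-ol | CCOCCO[C@H]1c2c(OCc3ccccc3)cc(OCc3ccccc3)c(Br)c2O[C@H](c2cc(OCc3ccccc3)c(OCc3ccccc3)c(OCc3ccccc3)c2)[C@@H]1O
F8 | step 10 | 8-bromo heptadeca-O-benzyl trimer (16 with bromine at C8 of the uppermost unit) | O=C(O[C@@H]1[C@@H](c2c(OCc7ccccc7)cc(OCc7ccccc7)c3c2O[C@H](c2ccc(OCc7ccccc7)c(OCc7ccccc7)c2)[C@H](O)C3)c2c(OCc7ccccc7)cc(OCc7ccccc7)c([C@H]3c4c(OCc7ccccc7)cc(OCc7ccccc7)c(Br)c4O[C@H](c4cc(OCc7ccccc7)c(OCc7ccccc7)c(OCc7ccccc7)c4)[C@@H]3O)c2O[C@@H]1c1cc(OCc7ccccc7)c(OCc7ccccc7)c(OCc7ccccc7)c1)c1cc(OCc7ccccc7)c(OCc7ccccc7)c(OCc7ccccc7)c1
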